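**Retrosynthetic overview**

1. Ring A is the dihydrobenzofuran that carries the Z-styryl group; ring B is the dihydrobenzofuran that carries the 7-OH and is bound through its C5 to C3 of ring A. The last events are base methanolysis of six silyl ethers and one acetate, after Lindlar semi-hydrogenation of a diarylalkyne to the Z-alkene.
2. Furan ring of ring A (formed second, step 14): [4+1] disconnection at O1–C2 and C2–C3 into an o-quinone methide (C3, from the aryllithium of ring-B bromide 10 and Boc-salicylaldehyde 16) and a chiral 4-acetoxybenzyl sulfonium ylide (C2).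
3. Furan ring of ring B (formed first, step 7): the five-membered ring O1–C2–C3–C3a–C7a comes by ring expansion from a three-membered ring, the spirocyclopropane C3a–C3–C2 on a cyclohexadienone. That cyclopropane forms in the same flask from the rhodium carbene of o-quinone diazide 8 and silylated resveratrol 2, so both aryl groups and both stereocentres of ring B arrive together.
4. Enabling feature: in ring B, C3a has the ring oxygen O1 on its neighbour C7a and C7 carries OH, so the benzo ring can be an o-quinone diazide (C3a=N2, C7a=O, 7-O silylated, 5-Br as handle for ring A). C2 carries a 4-oxygenated aryl group, which makes bond C3a–C2 of the cyclopropane a donor–acceptor bond that breaks, and C2 is then taken by the carbonyl oxygen.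
5. Building blocks: resveratrol, 4-bromo-2-methoxyphenol, 5-bromoresorcinol, tert-butyl(4-ethynylphenoxy)dimethylsilane, 4-(bromomethyl)phenyl acetate and isothiocineole.

Key step: step 7

Assumption: the sense of induction of Rh2(S-TCPTTL)4 (step 7) and of the (1R,4R,5R)-sulfide (step 14) is taken to give the configurations drawn; if it is the opposite, the mirror-image catalyst or sulfide is used.
Abbreviations: TBS = tert-butyldimethylsilyl; Boc = tert-butoxycarbonyl; locants are benzofuran locants.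

**Route**

Step 1
Reactants: 1 resveratrol
Product: 2 (E)-3,5,4'-tris(TBS-oxy)stilbene
Conditions: TBSCl (3.3 equiv), imidazole, DMF, rt
Reagents that add atoms: tert-butyldimethylsilyl chloride, CC(C)(C)[Si](C)(C)Cl
Why: Silyl ether formation on the three phenols keeps the 4'-oxygen a para donor for step 7 and gives groups that come off with mild base at the end.

Step 2
Reactants: 3 4-bromo-2-methoxyphenol
Product: 4 4-bromo-2-methoxy-6-nitrophenol
Conditions: HNO3 (65%, 1.05 equiv), AcOH, 0–10 °C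
Reagents that add atoms: nitric acid, O[N+](=O)[O-]
Why: Electrophilic aromatic nitration goes ortho to the free phenol, whose para position is blocked by bromine.

Step 3
Reactants: 4 4-bromo-2-methoxy-6-nitrophenol
Product: 5 5-bromo-3-nitrobenzene-1,2-diol
Conditions: BBr3, CH2Cl2, −78 °C to rt; then H2O
Reagents that add atoms: none
Why: BBr3 demethylation of the aryl methyl ether removes a group that could not be cleaved at the end beside the Z-stilbene.

Step 4
Reactants: 5 5-bromo-3-nitrobenzene-1,2-diol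
Product: 6 5-bromo-1,2-bis(TBS-oxy)-3-nitrobenzene
Conditions: TBSCl (2.4 equiv), imidazole, DMAP (cat.), DMF, rt
Reagents that add atoms: tert-butyldimethylsilyl chloride, CC(C)(C)[Si](C)(C)Cl
Why: Silylation of both catechol hydroxyls gives one defined compound, the oxygen next to the nitro group being differentiated later by the diazonium ion.

Step 5
Reactants: 6 5-bromo-1,2-bis(TBS-oxy)-3-nitrobenzene
Product: 7 5-bromo-2,3-bis(TBS-oxy)aniline
Conditions: H2 (1 atm), Pt/C (sulfided), EtOAc, rt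
Reagents that add atoms: none
Why: Catalytic hydrogenation of the nitro group over sulfided platinum should leave the aryl bromide and the silyl ethers untouched.

Step 6
Reactants: 7 5-bromo-2,3-bis(TBS-oxy)aniline
Product: 8 4-bromo-6-diazo-2-(TBS-oxy)cyclohexa-2,4-dien-1-one (o-quinone diazide)
Conditions: isoamyl nitrite, AcOH (cat.), MeOH/CH2Cl2, 0 °C, dark
Reagents that add atoms: isoamyl nitrite, CC(C)CCON=O
Why: Aprotic diazotisation gives an aryldiazonium ion whose ortho silyl ether is then a leaving group on oxygen, so methanol takes the silyl group and the neutral o-quinone diazide results while the meta silyl ether stays.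

Step 7
Reactants: 8 4-bromo-6-diazo-2-(TBS-oxy)cyclohexa-2,4-dien-1-one; 2 (E)-3,5,4'-tris(TBS-oxy)stilbene
Product: 10 (2R,3R)-5-bromo-7-(TBS-oxy)-3-[3,5-bis(TBS-oxy)phenyl]-2-[4-(TBS-oxy)phenyl]-2,3-dihydrobenzofuran, via spirocyclopropyl dienone 9 (not isolated)
Conditions: Rh2(S-TCPTTL)4 (dirhodium tetrakis[N-tetrachlorophthaloyl-(S)-tert-leucinate], 1 mol%), 2 (1.5 equiv), CH2Cl2, 0 °C to rt, slow addition of 8, dark
Reagents that add atoms: none
Why: Proposed new method: the dirhodium carboxylate and o-quinone diazide 8 should give, with loss of N2, an electrophilic quinoid rhodium carbene at C3a that adds to the stilbene double bond of 2 from the face chosen by the chiral carboxylate pocket; the first bond goes to the carbon bearing the 3,5-disilyloxyphenyl ring because the developing positive charge is then held by the 4-silyloxyphenyl ring, and closure gives the trans-spirocyclopropane 9 stereospecifically. In 9 the bond C3a–C2 lies between a donor (4-silyloxyphenyl) and an acceptor (the dienone) and should break heterolytically with aromatisation to a phenoxide/benzylic cation pair, whose O1–C2 closure is 5-exo-trig onto the quinone-methide-like cation; the overall cyclopropane-to-dihydrofuran 1,3-shift is a Cloke–Wilson rearrangement, here a ring expansion from three ring atoms (C3a, C3, C2) to five (plus C7a and O1). The closest known reactions are the cyclopropanation of alkenes with rhodium carbenes of p-quinone diazides (isolable spiro[2.5]octadienones), the formal [3+2] annulation of cyclic 2-diazo-1,3-diketones and diazonaphthoquinones with vinyl ethers and styrenes under divalent rhodium catalysis, and the ring-opening cyclisation of cyclohexane-1,3-dione-2-spirocyclopropanes; what has not been shown is the enantioselective version with a 1,2-diaryl alkene. C3 is set in the carbene addition under catalyst control and is not touched afterwards, and C2 is set in the ring closure anti to the C3 aryl group (trans, which is also the thermodynamic isomer because C2–O1 ionisation is reversible). The step needs regioselectivity (cleavage of C3a–C2 and not C3a–C3, secured by the donor 4-silyloxyphenyl against the non-donating 3,5-disilyloxyphenyl ring), chemoselectivity for the alkene over aromatic C–H insertion (the conjugated, para-donor-substituted alkene is the most nucleophilic site and is in excess) and facial selectivity (catalyst).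

Step 8
Reactants: 11 5-bromobenzene-1,3-diol (5-bromoresorcinol)
Product: 12 2-bromo-4,6-dihydroxybenzaldehyde
Conditions: POCl3, DMF, MeCN, 0 °C to rt; then H2O, 50 °C
Reagents that add atoms: N,N-dimethylformamide, CN(C)C=O; water, O
Why: Vilsmeier–Haack formylation attacks the position ortho/para to the two hydroxyls (the two such positions are equivalent; the one between the hydroxyls is not attacked).

Step 9
Reactants: 12 2-bromo-4,6-dihydroxybenzaldehyde
Product: 13 2-bromo-6-hydroxy-4-(TBS-oxy)benzaldehyde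
Conditions: TBSCl (1.05 equiv), imidazole, CH2Cl2/DMF, 0 °C
Reagents that add atoms: tert-butyldimethylsilyl chloride, CC(C)(C)[Si](C)(C)Cl
Why: Selective silylation of the para hydroxyl is expected because the ortho hydroxyl is held in a hydrogen bond to the aldehyde and is the less reactive one.

Step 10
Reactants: 13 2-bromo-6-hydroxy-4-(TBS-oxy)benzaldehyde; 14 tert-butyl(4-ethynylphenoxy)dimethylsilane
Product: 15 2-hydroxy-4-(TBS-oxy)-6-{[4-(TBS-oxy)phenyl]ethynyl}benzaldehyde
Conditions: Pd(PPh3)2Cl2 (3 mol%), CuI (5 mol%), Et3N, THF, 45 °C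
Reagents that add atoms: none
Why: Sonogashira coupling at the aryl bromide activated by the ortho formyl group installs the future styryl carbons as an alkyne that is inert to the organolithium, ylide and base steps.

Step 11
Reactants: 15 2-hydroxy-4-(TBS-oxy)-6-{[4-(TBS-oxy)phenyl]ethynyl}benzaldehyde
Product: 16 tert-butyl 2-formyl-5-(TBS-oxy)-3-{[4-(TBS-oxy)phenyl]ethynyl}phenyl carbonate
Conditions: Boc2O, iPr2NEt, DMAP (cat.), CH2Cl2, 0 °C
Reagents that add atoms: di-tert-butyl dicarbonate, CC(C)(C)OC(=O)OC(=O)OC(C)(C)C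
Why: Carbonate formation on the remaining phenol puts in place the acyl group that later migrates to the benzylic oxygen and serves as leaving group for o-quinone methide formation.

Step 12
Reactants: 17 (1R,4R,5R)-4,7,7-trimethyl-6-thiabicyclo[3.2.1]octane (isothiocineole); 18 4-(bromomethyl)phenyl acetate
Product: 19 (1R,4R,5R)-6-(4-acetoxybenzyl)-4,7,7-trimethyl-6-thiabicyclo[3.2.1]octan-6-ium tetrafluoroborate
Conditions: NaBF4, CH2Cl2/H2O, rt
Reagents that add atoms: sodium tetrafluoroborate, [Na+].F[B-](F)(F)F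
Why: S-Alkylation of the sulfide by the benzylic bromide with exchange to the non-nucleophilic tetrafluoroborate gives the chiral benzylsulfonium salt.

Step 13
Reactants: 10 (2R,3R)-5-bromo-7-(TBS-oxy)-3-[3,5-bis(TBS-oxy)phenyl]-2-[4-(TBS-oxy)phenyl]-2,3-dihydrobenzofuran; 16 tert-butyl 2-formyl-5-(TBS-oxy)-3-{[4-(TBS-oxy)phenyl]ethynyl}phenyl carbonate
Product: 22 5-(TBS-oxy)-3-{[4-(TBS-oxy)phenyl]ethynyl}-2-{[ring-B-5-yl](4-methylphenylsulfonyl)methyl}phenol (ring-B-5-yl = the aryl group of 10 bound through C5; both epimers at the sulfonyl carbon), via aryllithium 20 (not isolated), via lithium phenoxide carbonate 21 (not isolated)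
Conditions: t-BuLi (2.0 equiv), THF, −78 °C; then 16, −78 °C; then p-toluenesulfinic acid (3 equiv), CH2Cl2, −78 to 0 °C
Reagents that add atoms: p-toluenesulfinic acid, Cc1ccc(cc1)S(=O)O
Why: Bromine–lithium exchange, 1,2-addition of aryllithium 20 to the aldehyde, O-to-O Boc transfer through a six-membered transition state to phenoxide 21 and, on acidification, loss of tert-butyl carbonate with capture of the o-quinone methide by sulfinate at sulfur (sulfa-Michael addition) should give the bench-stable sulfone, whose new uncontrolled carbon stereocentre is erased again in step 14.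

Step 14
Reactants: 22 the sulfone of step 13; 19 (1R,4R,5R)-6-(4-acetoxybenzyl)-4,7,7-trimethyl-6-thiabicyclo[3.2.1]octan-6-ium tetrafluoroborate
Product: 24 (2S,3S)-2-(4-acetoxyphenyl)-6-(TBS-oxy)-4-{[4-(TBS-oxy)phenyl]ethynyl}-3-[(2R,3R)-7-(TBS-oxy)-3-(3,5-bis(TBS-oxy)phenyl)-2-(4-(TBS-oxy)phenyl)-2,3-dihydrobenzofuran-5-yl]-2,3-dihydrobenzofuran, via o-quinone methide 23 (not isolated)
Conditions: Cs2CO3 (3 equiv), 19 (1.5 equiv), MeCN, 0 °C to rt
Reagents that add atoms: none
Why: This is the known [4+1] annulation of o-quinone methides with sulfonium ylides, in which carbonate turns 22 into 23 (E1cB loss of sulfinate) and 19 into its ylide, conjugate addition to the exocyclic carbon is followed by SN2 displacement of the sulfide by the phenoxide (5-exo-tet, inversion at C2, kept clean by the non-ionising 4-acetoxyphenyl group), the bicyclic sulfide fixes the reacting ylide face (C2) and the anti betaine leads to the trans ring (C3).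

Step 15
Reactants: 24 the alkyne of step 14
Product: 25 (2S,3S)-2-(4-acetoxyphenyl)-6-(TBS-oxy)-4-[(Z)-2-(4-(TBS-oxy)phenyl)ethenyl]-3-[(2R,3R)-7-(TBS-oxy)-3-(3,5-bis(TBS-oxy)phenyl)-2-(4-(TBS-oxy)phenyl)-2,3-dihydrobenzofuran-5-yl]-2,3-dihydrobenzofuran
Conditions: H2 (1 atm), Pd/CaCO3 poisoned with Pb(OAc)2 (Lindlar catalyst), quinoline, EtOAc, rt, dark
Reagents that add atoms: none
Why: Lindlar semi-hydrogenation adds H2 syn to the diarylalkyne on poisoned palladium and should stop at the Z-alkene.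

Step 16
Reactants: 25 the Z-alkene of step 15
Product: 26 (2R,3R)-3-(3,5-dihydroxyphenyl)-2-(4-hydroxyphenyl)-5-{(2S,3S)-6-hydroxy-2-(4-hydroxyphenyl)-4-[(Z)-2-(4-hydroxyphenyl)ethenyl]-2,3-dihydrobenzofuran-3-yl}-2,3-dihydrobenzofuran-7-ol (CNP0172909.2)
Conditions: K2CO3 (4 equiv), MeOH/THF (degassed), rt, dark; then AcOH
Reagents that add atoms: none
Why: Base-mediated methanolysis (transesterification of the aryl acetate and cleavage of the six aryl silyl ethers by methoxide) should free all seven phenols without acid, which the Z-stilbene next to the electron-rich rings would not tolerate.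

**Compound list**

1 | resveratrol | Oc1ccc(/C=C/c2cc(O)cc(O)c2)cc1 | starting material
2 | (E)-3,5,4'-tris(TBS-oxy)stilbene | CC(C)(C)[Si](C)(C)Oc1ccc(/C=C/c2cc(O[Si](C)(C)C(C)(C)C)cc(O[Si](C)(C)C(C)(C)C)c2)cc1 | intermediate
3 | 4-bromo-2-methoxyphenol | COc1cc(Br)ccc1O | starting material
4 | 4-bromo-2-methoxy-6-nitrophenol | COc1cc(Br)cc([N+](=O)[O-])c1O | intermediate
5 | 5-bromo-3-nitrobenzene-1,2-diol | Oc1cc(Br)cc([N+](=O)[O-])c1O | intermediate
6 | 5-bromo-1,2-bis(TBS-oxy)-3-nitrobenzene | CC(C)(C)[Si](C)(C)Oc1cc(Br)cc([N+](=O)[O-])c1O[Si](C)(C)C(C)(C)C | intermediate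
7 | 5-bromo-2,3-bis(TBS-oxy)aniline | CC(C)(C)[Si](C)(C)Oc1cc(Br)cc(N)c1O[Si](C)(C)C(C)(C)C | intermediate
8 | 4-bromo-6-diazo-2-(TBS-oxy)cyclohexa-2,4-dien-1-one | [N-]=[N+]=C1C=C(Br)C=C(O[Si](C)(C)C(C)(C)C)C1=O | intermediate
9 | trans-7-bromo-1-[3,5-bis(TBS-oxy)phenyl]-2-[4-(TBS-oxy)phenyl]-5-(TBS-oxy)spiro[2.5]octa-5,7-dien-4-one (spiro centre not assigned) | O=C1C(O[Si](C)(C)C(C)(C)C)=CC(Br)=CC12[C@@H](c1cc(O[Si](C)(C)C(C)(C)C)cc(O[Si](C)(C)C(C)(C)C)c1)[C@@H]2c1ccc(O[Si](C)(C)C(C)(C)C)cc1 | intermediate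
10 | (2R,3R)-5-bromo-7-(TBS-oxy)-3-[3,5-bis(TBS-oxy)phenyl]-2-[4-(TBS-oxy)phenyl]-2,3-dihydrobenzofuran | Brc1cc(O[Si](C)(C)C(C)(C)C)c2c(c1)[C@@H](c1cc(O[Si](C)(C)C(C)(C)C)cc(O[Si](C)(C)C(C)(C)C)c1)[C@H](c1ccc(O[Si](C)(C)C(C)(C)C)cc1)O2 | intermediate
11 | 5-bromobenzene-1,3-diol | Oc1cc(O)cc(Br)c1 | starting material
12 | 2-bromo-4,6-dihydroxybenzaldehyde | O=Cc1c(O)cc(O)cc1Br | intermediate
13 | 2-bromo-6-hydroxy-4-(TBS-oxy)benzaldehyde | O=Cc1c(O)cc(O[Si](C)(C)C(C)(C)C)cc1Br | intermediate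
14 | tert-butyl(4-ethynylphenoxy)dimethylsilane | C#Cc1ccc(O[Si](C)(C)C(C)(C)C)cc1 | starting material
15 | 2-hydroxy-4-(TBS-oxy)-6-{[4-(TBS-oxy)phenyl]ethynyl}benzaldehyde | O=Cc1c(O)cc(O[Si](C)(C)C(C)(C)C)cc1C#Cc1ccc(O[Si](C)(C)C(C)(C)C)cc1 | intermediate
16 | tert-butyl 2-formyl-5-(TBS-oxy)-3-{[4-(TBS-oxy)phenyl]ethynyl}phenyl carbonate | O=Cc1c(OC(=O)OC(C)(C)C)cc(O[Si](C)(C)C(C)(C)C)cc1C#Cc1ccc(O[Si](C)(C)C(C)(C)C)cc1 | intermediate
17 | (1R,4R,5R)-4,7,7-trimethyl-6-thiabicyclo[3.2.1]octane | C[C@@H]1CC[C@@H]2C[C@H]1SC2(C)C | starting material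
18 | 4-(bromomethyl)phenyl acetate | CC(=O)Oc1ccc(CBr)cc1 | starting material
19 | (1R,4R,5R)-6-(4-acetoxybenzyl)-4,7,7-trimethyl-6-thiabicyclo[3.2.1]octan-6-ium tetrafluoroborate | C[C@@H]1CC[C@@H]2C[C@H]1[S+](Cc1ccc(OC(C)=O)cc1)C2(C)C.F[B-](F)(F)F | intermediate
20 | aryllithium (10 with Li in place of Br) | [Li]c1cc(O[Si](C)(C)C(C)(C)C)c2c(c1)[C@@H](c1cc(O[Si](C)(C)C(C)(C)C)cc(O[Si](C)(C)C(C)(C)C)c1)[C@H](c1ccc(O[Si](C)(C)C(C)(C)C)cc1)O2 | intermediate
21 | lithium phenoxide with the benzylic tert-butyl carbonate (after Boc transfer) | [Li+].[O-]c1cc(O[Si](C)(C)C(C)(C)C)cc(C#Cc2ccc(O[Si](C)(C)C(C)(C)C)cc2)c1C(OC(=O)OC(C)(C)C)c1cc(O[Si](C)(C)C(C)(C)C)c2c(c1)[C@@H](c1cc(O[Si](C)(C)C(C)(C)C)cc(O[Si](C)(C)C(C)(C)C)c1)[C@H](c1ccc(O[Si](C)(C)C(C)(C)C)cc1)O2 | intermediate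
22 | sulfone: 2-{[ring-B-5-yl](4-methylphenylsulfonyl)methyl}-5-(TBS-oxy)-3-{[4-(TBS-oxy)phenyl]ethynyl}phenol | Cc1ccc(cc1)S(=O)(=O)C(c1cc(O[Si](C)(C)C(C)(C)C)c2c(c1)[C@@H](c1cc(O[Si](C)(C)C(C)(C)C)cc(O[Si](C)(C)C(C)(C)C)c1)[C@H](c1ccc(O[Si](C)(C)C(C)(C)C)cc1)O2)c1c(O)cc(O[Si](C)(C)C(C)(C)C)cc1C#Cc1ccc(O[Si](C)(C)C(C)(C)C)cc1 | intermediate
23 | o-quinone methide of ring A (exocyclic geometry not assigned) | O=C1C=C(O[Si](C)(C)C(C)(C)C)C=C(C#Cc2ccc(O[Si](C)(C)C(C)(C)C)cc2)C1=Cc1cc(O[Si](C)(C)C(C)(C)C)c2c(c1)[C@@H](c1cc(O[Si](C)(C)C(C)(C)C)cc(O[Si](C)(C)C(C)(C)C)c1)[C@H](c1ccc(O[Si](C)(C)C(C)(C)C)cc1)O2 | intermediate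
24 | alkyne bis(dihydrobenzofuran), (2S,3S) in ring A and (2R,3R) in ring B | CC(C)(C)[Si](C)(C)Oc1ccc(C#Cc2cc(O[Si](C)(C)C(C)(C)C)cc3c2[C@H](c2cc(O[Si](C)(C)C(C)(C)C)c4c(c2)[C@@H](c2cc(O[Si](C)(C)C(C)(C)C)cc(O[Si](C)(C)C(C)(C)C)c2)[C@H](c2ccc(O[Si](C)(C)C(C)(C)C)cc2)O4)[C@@H](c2ccc(OC(C)=O)cc2)O3)cc1 | intermediate
25 | Z-alkene, hexa-TBS monoacetate of the target | CC(C)(C)[Si](C)(C)Oc1ccc(/C=C\c2cc(O[Si](C)(C)C(C)(C)C)cc3c2[C@H](c2cc(O[Si](C)(C)C(C)(C)C)c4c(c2)[C@@H](c2cc(O[Si](C)(C)C(C)(C)C)cc(O[Si](C)(C)C(C)(C)C)c2)[C@H](c2ccc(O[Si](C)(C)C(C)(C)C)cc2)O4)[C@@H](c2ccc(OC(C)=O)cc2)O3)cc1 | intermediate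
26 | CNP0172909.2 | Oc1ccc(/C=C\c2cc(O)cc3c2[C@H](c2cc(O)c4c(c2)[C@@H](c2cc(O)cc(O)c2)[C@H](c2ccc(O)cc2)O4)[C@@H](c2ccc(O)cc2)O3)cc1 | target

**Step count and risks**

Total step count: 16. Longest linear sequence: 10 steps (3 → 4 → 5 → 6 → 7 → 8 → 10 → 22 → 24 → 25 → 26; steps 2–7 and 13–16).

Steps most likely to fail:

1. Step 7 (Proposed new method). The carbene may add to the trans-disubstituted alkene with poor facial selectivity, or be diverted into aromatic substitution of the 3,5-disilyloxyphenyl ring, carbene dimerisation or Wolff ring contraction. The fallback uses only known reaction types, sets out from 3 and returns at 10. Magnesium-mediated ortho-formylation of 3 (MgCl2, Et3N, paraformaldehyde, MeCN, reflux) gives 5-bromo-2-hydroxy-3-methoxybenzaldehyde F1. Boc2O/DMAP gives 4-bromo-2-formyl-6-methoxyphenyl tert-butyl carbonate F2. Addition of commercial 3,5-dimethoxyphenylmagnesium chloride at −78 °C, followed by p-toluenesulfinic acid (Boc transfer, o-quinone methide, sulfinate capture as in step 13), gives 4-bromo-2-[(3,5-dimethoxyphenyl)(4-methylphenylsulfonyl)methyl]-6-methoxyphenol F3. [4+1] annulation of F3 (Cs2CO3, MeCN) with (1S,4S,5S)-6-(4-methoxybenzyl)-4,7,7-trimethyl-6-thiabicyclo[3.2.1]octan-6-ium tetrafluoroborate F4 (from the enantiomer of 17, 4-methoxybenzyl bromide and NaBF4) gives (2R,3R)-5-bromo-3-(3,5-dimethoxyphenyl)-7-methoxy-2-(4-methoxyphenyl)-2,3-dihydrobenzofuran F5. BBr3 (CH2Cl2, −78 °C to 0 °C) cleaves the four methyl ethers to (2R,3R)-5-bromo-3-(3,5-dihydroxyphenyl)-2-(4-hydroxyphenyl)-2,3-dihydrobenzofuran-7-ol F6; C3 cannot epimerise and C2 recloses trans. TBSCl/imidazole then gives 10.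

2. Step 14. The ylide may discriminate the two faces poorly, the phenoxide may be O-benzylated by the sulfonium salt, or the acetate may be lost so that the sulfonium salt collapses to a p-quinone methide. The fallback sets out from 22 and returns at 24, and builds C2 as a carbonyl carbon instead of an ylide carbon. Compound 22 with Cs2CO3 releases 23 in the presence of 4-formylphenyl acetate and a thiazolium-derived N-heterocyclic carbene (3-benzyl-5-(2-hydroxyethyl)-4-methylthiazolium chloride); Stetter-type 1,4-acylation of the o-quinone methide gives the α,α-diaryl ketone F7. Asymmetric transfer hydrogenation (RuCl(p-cymene)(TsDPEN) of the required handedness, HCO2H/Et3N) with dynamic kinetic resolution through the easily enolised diarylmethine aims at the (1R,2S)-alcohol F8. Mitsunobu etherification (PPh3, DIAD, THF) closes O1–C2 with inversion to give 24; alcohol of the other C3 configuration would close to the cis ring, which is removed by chromatography.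

3. Step 13. The Boc transfer may be incomplete, the o-quinone methide may form early and take up a second aryllithium or dimerise, or the aryllithium may be quenched by proton transfer. The fallback sets out from 15 (with 10) and returns at 22, and separates the events without the Boc relay. Compound 15 is deprotonated with NaH (THF, 0 °C) and the sodium phenoxide is added to aryllithium 20 at −78 °C; NH4Cl quench gives the isolable diol 2-[hydroxy(ring-B-5-yl)methyl]-5-(TBS-oxy)-3-{[4-(TBS-oxy)phenyl]ethynyl}phenol F9. p-Toluenesulfinic acid in CH2Cl2 at rt (acid-mediated substitution through 23) converts F9 into 22.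

**Further compounds**

F1 | step 7 | 5-bromo-2-hydroxy-3-methoxybenzaldehyde | COc1cc(Br)cc(C=O)c1O
F2 | step 7 | 4-bromo-2-formyl-6-methoxyphenyl tert-butyl carbonate | COc1cc(Br)cc(C=O)c1OC(=O)OC(C)(C)C
F3 | step 7 | 4-bromo-2-[(3,5-dimethoxyphenyl)(4-methylphenylsulfonyl)methyl]-6-methoxyphenol | COc1cc(OC)cc(c1)C(c1cc(Br)cc(OC)c1O)S(=O)(=O)c1ccc(C)cc1
F4 | step 7 | (1S,4S,5S)-6-(4-methoxybenzyl)-4,7,7-trimethyl-6-thiabicyclo[3.2.1]octan-6-ium tetrafluoroborate | C[C@H]1CC[C@H]2C[C@@H]1[S+](Cc1ccc(OC)cc1)C2(C)C.F[B-](F)(F)F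
F5 | step 7 | (2R,3R)-5-bromo-3-(3,5-dimethoxyphenyl)-7-methoxy-2-(4-methoxyphenyl)-2,3-dihydrobenzofuran | Brc1cc(OC)c2c(c1)[C@@H](c1cc(OC)cc(OC)c1)[C@H](c1ccc(OC)cc1)O2
F6 | step 7 | (2R,3R)-5-bromo-3-(3,5-dihydroxyphenyl)-2-(4-hydroxyphenyl)-2,3-dihydrobenzofuran-7-ol | Brc1cc(O)c2c(c1)[C@@H](c1cc(O)cc(O)c1)[C@H](c1ccc(O)cc1)O2
F7 | step 14 | 1-(4-acetoxyphenyl)-2-[2-hydroxy-4-(TBS-oxy)-6-{[4-(TBS-oxy)phenyl]ethynyl}phenyl]-2-(ring-B-5-yl)ethanone (C2 epimers) | CC(=O)Oc1ccc(cc1)C(=O)C(c1cc(O[Si](C)(C)C(C)(C)C)c2c(c1)[C@@H](c1cc(O[Si](C)(C)C(C)(C)C)cc(O[Si](C)(C)C(C)(C)C)c1)[C@H](c1ccc(O[Si](C)(C)C(C)(C)C)cc1)O2)c1c(O)cc(O[Si](C)(C)C(C)(C)C)cc1C#Cc1ccc(O[Si](C)(C)C(C)(C)C)cc1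
F8 | step 14 | (1R,2S)-1-(4-acetoxyphenyl)-2-[2-hydroxy-4-(TBS-oxy)-6-{[4-(TBS-oxy)phenyl]ethynyl}phenyl]-2-(ring-B-5-yl)ethanol | Oc1cc(O[Si](C)(C)C(C)(C)C)cc(C#Cc2ccc(O[Si](C)(C)C(C)(C)C)cc2)c1[C@H](c1cc(O[Si](C)(C)C(C)(C)C)c2c(c1)[C@@H](c1cc(O[Si](C)(C)C(C)(C)C)cc(O[Si](C)(C)C(C)(C)C)c1)[C@H](c1ccc(O[Si](C)(C)C(C)(C)C)cc1)O2)[C@@H](O)c1ccc(OC(C)=O)cc1
F9 | step 13 | 2-[hydroxy(ring-B-5-yl)methyl]-5-(TBS-oxy)-3-{[4-(TBS-oxy)phenyl]ethynyl}phenol (carbinol epimers) | Oc1cc(O[Si](C)(C)C(C)(C)C)cc(C#Cc2ccc(O[Si](C)(C)C(C)(C)C)cc2)c1C(O)c1cc(O[Si](C)(C)C(C)(C)C)c2c(c1)[C@@H](c1cc(O[Si](C)(C)C(C)(C)C)cc(O[Si](C)(C)C(C)(C)C)c1)[C@H](c1ccc(O[Si](C)(C)C(C)(C)C)cc1)O2
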